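The C4–C5 bond (germacrane numbering) is the only C–C bond shared by the 4,5-oxirane and the cyclodecane, and C4 carries the C15 methyl: the retron of a sulfur-ylide epoxidation of a methyl ketone. An intramolecular Corey–Chaykovsky reaction should therefore close the ten-membered ring and the trans-epoxide and set C4 and C5 in one operation. Its precursor is an open-chain C5 diphenylsulfonium salt that already holds the C4 methyl ketone, the 1,10-epoxide, the C2 angelate and a C6 PMB ether. C5–C10, C14 and the isopropyl group come from (−)-menthone, whose ring is the latent C5–C10-bonded (eudesmane-type) ring of the germacrane.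

Key step: step 15

Remark: all seco intermediates keep germacrane numbering (ring C1–C10, C14 on C10, C15 on C4, isopropyl on C7); (−)-menthone, angelic acid and all reagents are taken as commercial.

Step 1
Reactants: 1 (−)-menthone
Product: 3 (S)-piperitone, via silyl enol ether 2 (not isolated)
Conditions: LDA, THF, −78 °C, then TMSCl; crude 2, Pd(OAc)2 (10 mol%), O2 (1 atm), DMSO, 25 °C
Reagents that add atoms: none
Why: Kinetic deprotonation occurs at the CH2 flank and Saegusa–Ito dehydrogenation of enol ether 2 (β-hydride elimination toward the methyl-bearing carbon) should give the enone without touching the isopropyl-bearing stereocentre.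

Step 2
Reactants: 3 (S)-piperitone
Product: 4 (1R,6S)-cis-piperitol
Conditions: L-Selectride, THF, −78 °C; NaOH, H2O2, 0 °C
Reagents that add atoms: none
Why: 1,2-Reduction of the β-methyl enone by a bulky hydride, which should attack the carbonyl face opposite the adjacent isopropyl group and so place OH cis to it (1R).

Step 3
Reactants: 4 (1R,6S)-cis-piperitol
Product: 5 cis-piperitol PMB ether
Conditions: NaH, PMBCl, Bu4NI (cat.), THF/DMF, 0 → 23 °C
Reagents that add atoms: 4-methoxybenzyl chloride, COc1ccc(CCl)cc1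
Why: Williamson etherification of the allylic alkoxide; no stereocentre is touched.

Step 4
Reactants: 5 cis-piperitol PMB ether
Product: 7 keto alcohol, via keto aldehyde 6 (not isolated)
Conditions: O3, CH2Cl2, −78 °C (Sudan III end point); PPh3, −78 → 23 °C; then NaBH(OAc)3, AcOH, 0 °C
Reagents that add atoms: ozone, [O-][O+]=O
Why: Ozonolysis cleaves the only alkene (the anisyl ring reacts more slowly) into the C10 methyl ketone and the C5 α-alkoxy aldehyde, and NaBH(OAc)3 reduces aldehydes but not ketones, so the two ends of the former ring are differentiated in one pot.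

Step 5
Reactants: 7 keto alcohol
Product: 8 TBS-protected ketone
Conditions: TBSCl, imidazole, DMF, 23 °C
Reagents that add atoms: tert-butyldimethylsilyl chloride, CC(C)(C)[Si](C)(C)Cl
Why: Imidazole-promoted silylation of the primary alcohol.

Step 6
Reactants: 8 TBS-protected ketone
Product: 10 terminal alkyne, via enol phosphate 9 (not isolated)
Conditions: LDA (1.1 equiv), THF, −78 °C; ClP(O)(OEt)2, −78 → 23 °C; LDA (2.3 equiv), −78 → 23 °C
Reagents that add atoms: none
Why: Methyl ketone to alkyne by kinetic enolisation toward CH3, O-phosphorylation and base-induced β-elimination of the enol phosphate; C6 and C7 carry no acidic hydrogen.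

Step 7
Reactants: 10 terminal alkyne
Product: 13 (E)-allylic alcohol, via alkenylalane 11 (not isolated), via lithium alanate 12 (not isolated)
Conditions: Me3Al, Cp2ZrCl2 (cat.), CH2Cl2, 0 → 23 °C; then n-BuLi, THF, −78 °C; (CH2O)n, −78 → 23 °C
Reagents that add atoms: trimethylaluminium, C[Al](C)C; paraformaldehyde (as formaldehyde), C=O
Why: Negishi zirconium-catalysed carboalumination adds Me–Al syn with Al at the terminus, and the ate complex should add to formaldehyde with retention, fixing the (E)-C1=C10 geometry and the C14 methyl.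

Step 8
Reactants: 13 (E)-allylic alcohol
Product: 14 (E)-enal
Conditions: MnO2, CH2Cl2, 23 °C
Reagents that add atoms: none
Why: Chemoselective MnO2 oxidation of the allylic alcohol without E/Z isomerisation.

Step 9
Reactants: 14 (E)-enal
Product: 15 (R)-dienol
Conditions: (R)-BINOL (20 mol%), Ti(OiPr)4 (10 mol%), 4 Å MS, methallyl-SnBu3, CH2Cl2, −20 °C; aq. KF
Reagents that add atoms: tributyl(2-methylprop-2-en-1-yl)stannane, CC(=C)C[Sn](CCCC)(CCCC)CCCC
Why: Keck asymmetric allylation, in which the (R)-BINOL–Ti(IV) Lewis acid should direct the methallylstannane to the Re face of the aldehyde (1,2-addition) and set C2 as R; the 1,1-disubstituted alkene is the masked C4 ketone.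

Step 10
Reactants: 15 (R)-dienol
Product: 16 threo epoxy alcohol
Conditions: mCPBA (1.05 equiv), NaHCO3, CH2Cl2, −20 → 0 °C
Reagents that add atoms: mCPBA, OOC(=O)c1cccc(Cl)c1
Why: Henbest hydroxyl-directed epoxidation of the more nucleophilic trisubstituted allylic alkene; A(1,3) strain with the C14 methyl holds C2–H in the alkene plane, so the hydrogen-bonded peracid should deliver oxygen to give the threo (1S,10S) epoxy alcohol.

Step 11
Reactants: 16 threo epoxy alcohol; 17 angelic acid
Product: 19 epoxy angelate, via mixed anhydride 18 (not isolated)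
Conditions: 17, 2,4,6-trichlorobenzoyl chloride, Et3N, toluene, 23 °C; then 16, toluene, 80 °C
Reagents that add atoms: none
Why: Yamaguchi-type esterification through the mixed anhydride, attacked at the less hindered angeloyl carbonyl; DMAP-free conditions should avoid Z→E isomerisation to the tiglate.

Step 12
Reactants: 19 epoxy angelate
Product: 20 keto angelate
Conditions: OsO4 (2 mol%), NaIO4, 2,6-lutidine, dioxane/H2O, 23 °C
Reagents that add atoms: sodium periodate, [Na+].[O-]I(=O)(=O)=O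
Why: Lemieux–Johnson oxidation, selective for the electron-rich 1,1-disubstituted alkene over the conjugated, trisubstituted angelate, should unveil the C4 methyl ketone under buffered conditions that do not eliminate the β-acyloxy group.

Step 13
Reactants: 20 keto angelate
Product: 21 hydroxy ketone
Conditions: HF·pyridine, pyridine, THF, 0 °C
Reagents that add atoms: none
Why: Buffered fluoride desilylation of the primary TBS ether; epoxide, PMB ether and β-acyloxy ketone should survive the near-neutral medium.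

Step 14
Reactants: 21 hydroxy ketone
Product: 23 sulfonium triflate, via primary triflate 22 (not isolated)
Conditions: Tf2O, 2,6-di-tert-butyl-4-methylpyridine, CH2Cl2, −78 °C; then Ph2S (5 equiv), −78 → 23 °C
Reagents that add atoms: triflic anhydride, O=S(=O)(OS(=O)(=O)C(F)(F)F)C(F)(F)F; diphenyl sulfide, c1ccc(Sc2ccccc2)cc1
Why: O-Triflation of the primary alcohol followed by SN2 S-alkylation of diphenyl sulfide should give the sulfonium salt, the hindered non-nucleophilic base preventing epoxide opening and enol triflate formation.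

Step 15
Reactants: 23 sulfonium triflate
Product: 26 macrocyclic diepoxide PMB ether, via sulfonium ylide 24 (not isolated), via anti-betaine 25 (not isolated)
Conditions: KHMDS (1.05 equiv), THF, −78 → −30 °C, slow addition of 23 (final 1 mM)
Reagents that add atoms: none
Why: Proposed new method: KHMDS removes the most acidic proton, the C5–H next to S+ (the S-phenyl groups carry no α-hydrogen and the methyl ketone is several pKa units less acidic), to give ylide 24, whose carbanion adds to the C4 ketone to form anti-betaine 25 before the C4 alkoxide expels Ph2S by intramolecular SN2 at C5. The closest known reactions are the Corey–Chaykovsky epoxidation of ketones by diphenylsulfonium alkylides and intramolecular sulfonium-ylide epoxy-annulations that close five- to seven-membered rings; a ten-membered closure has not been shown, hence the label. The cyclodecane closes 10-exo-trig in the C–C bond-forming step and the oxirane 3-exo-tet in the displacement. C5 is controlled by the C6 stereocentre (the ketone should approach the ylide face anti to the C7 branch with C6–H turned toward the bulky Ph2S+ group, and SN2 inversion then gives 5S with O5 threo to O6), and C4 by the macrocyclic transition state, in which C3–C4 and C5–C6 are antiperiplanar as in an (E)-cyclodecene so that Ph2S+ stays outside the ring and the trans-oxirane (4S) results. The step needs addition to the ketone rather than to the angelate carbonyl or the 1,10-epoxide, no β-elimination of the C6 oxygen and no oligomerisation. These are secured by the higher electrophilicity of the ketone, the poor leaving-group ability of the PMB alkoxide (the reason for an ether and not an ester at C6), the low basicity of the ylide and high dilution at low temperature.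

Step 16
Reactants: 26 macrocyclic diepoxide PMB ether
Product: 27 6-hydroxy diepoxide
Conditions: DDQ, CH2Cl2/pH 7 buffer, 0 °C
Reagents that add atoms: none
Why: Oxidative PMB cleavage by DDQ through the benzylic oxocarbenium ion, hydrolysed by water; esters and epoxides are inert and the buffer should suppress acid-induced epoxide opening.

Step 17
Reactants: 27 6-hydroxy diepoxide
Product: 28 CNP0311463.1
Conditions: Ac2O, pyridine, DMAP (cat.), CH2Cl2, 0 → 23 °C
Reagents that add atoms: acetic anhydride, CC(=O)OC(C)=O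
Why: Nucleophile-catalysed acetylation of the remaining secondary alcohol should give the target without touching any stereocentre.

Compound list
1 | (−)-menthone, (2S,5R)-5-methyl-2-(propan-2-yl)cyclohexan-1-one | CC(C)[C@@H]1CC[C@@H](C)CC1=O | starting material
2 | trimethyl{[(3R,6S)-3-methyl-6-(propan-2-yl)cyclohex-1-en-1-yl]oxy}silane | CC(C)[C@@H]1CC[C@@H](C)C=C1O[Si](C)(C)C | intermediate
3 | (S)-piperitone, (6S)-3-methyl-6-(propan-2-yl)cyclohex-2-en-1-one | CC(C)[C@@H]1CCC(C)=CC1=O | intermediate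
4 | cis-piperitol, (1R,6S)-3-methyl-6-(propan-2-yl)cyclohex-2-en-1-ol | CC(C)[C@@H]1CCC(C)=C[C@@H]1O | intermediate
5 | 1-methoxy-4-({[(1R,6S)-3-methyl-6-(propan-2-yl)cyclohex-2-en-1-yl]oxy}methyl)benzene | CC(C)[C@@H]1CCC(C)=C[C@@H]1OCc2ccc(OC)cc2 | intermediate
6 | (2R,3S)-2-[(4-methoxyphenyl)methoxy]-6-oxo-3-(propan-2-yl)heptanal | O=C[C@H](OCc1ccc(OC)cc1)[C@H](C(C)C)CCC(C)=O | intermediate
7 | (5S,6R)-7-hydroxy-6-[(4-methoxyphenyl)methoxy]-5-(propan-2-yl)heptan-2-one | OC[C@H](OCc1ccc(OC)cc1)[C@H](C(C)C)CCC(C)=O | intermediate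
8 | (5S,6R)-7-[(tert-butyldimethylsilyl)oxy]-6-[(4-methoxyphenyl)methoxy]-5-(propan-2-yl)heptan-2-one | CC(C)(C)[Si](C)(C)OC[C@H](OCc1ccc(OC)cc1)[C@H](C(C)C)CCC(C)=O | intermediate
9 | diethyl (5S,6R)-7-[(tert-butyldimethylsilyl)oxy]-6-[(4-methoxyphenyl)methoxy]-5-(propan-2-yl)hept-1-en-2-yl phosphate | CC(C)(C)[Si](C)(C)OC[C@H](OCc1ccc(OC)cc1)[C@H](C(C)C)CCC(=C)OP(=O)(OCC)OCC | intermediate
10 | tert-butyl{[(2R,3S)-2-[(4-methoxyphenyl)methoxy]-3-(propan-2-yl)hept-6-yn-1-yl]oxy}dimethylsilane | CC(C)(C)[Si](C)(C)OC[C@H](OCc1ccc(OC)cc1)[C@H](C(C)C)CCC#C | intermediate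
11 | [(1E,5S,6R)-7-[(tert-butyldimethylsilyl)oxy]-6-[(4-methoxyphenyl)methoxy]-2-methyl-5-(propan-2-yl)hept-1-en-1-yl]dimethylalane | CC(C)(C)[Si](C)(C)OC[C@H](OCc1ccc(OC)cc1)[C@H](C(C)C)CC/C(C)=C/[Al](C)C | intermediate
12 | lithium butyl[(1E,5S,6R)-7-[(tert-butyldimethylsilyl)oxy]-6-[(4-methoxyphenyl)methoxy]-2-methyl-5-(propan-2-yl)hept-1-en-1-yl]dimethylaluminate | CC(C)(C)[Si](C)(C)OC[C@H](OCc1ccc(OC)cc1)[C@H](C(C)C)CC/C(C)=C/[Al-](C)(C)CCCC.[Li+] | intermediate
13 | (2E,6S,7R)-8-[(tert-butyldimethylsilyl)oxy]-7-[(4-methoxyphenyl)methoxy]-3-methyl-6-(propan-2-yl)oct-2-en-1-ol | CC(C)(C)[Si](C)(C)OC[C@H](OCc1ccc(OC)cc1)[C@H](C(C)C)CC/C(C)=C/CO | intermediate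
14 | (2E,6S,7R)-8-[(tert-butyldimethylsilyl)oxy]-7-[(4-methoxyphenyl)methoxy]-3-methyl-6-(propan-2-yl)oct-2-enal | CC(C)(C)[Si](C)(C)OC[C@H](OCc1ccc(OC)cc1)[C@H](C(C)C)CC/C(C)=C/C=O | intermediate
15 | (4R,5E,9S,10R)-11-[(tert-butyldimethylsilyl)oxy]-10-[(4-methoxyphenyl)methoxy]-2,6-dimethyl-9-(propan-2-yl)undeca-1,5-dien-4-ol | CC(C)(C)[Si](C)(C)OC[C@H](OCc1ccc(OC)cc1)[C@H](C(C)C)CC/C(C)=C/[C@H](O)CC(C)=C | intermediate
16 | (1R)-1-[(2S,3S)-3-{(3S,4R)-5-[(tert-butyldimethylsilyl)oxy]-4-[(4-methoxyphenyl)methoxy]-3-(propan-2-yl)pentyl}-3-methyloxiran-2-yl]-3-methylbut-3-en-1-ol | CC(C)(C)[Si](C)(C)OC[C@H](OCc1ccc(OC)cc1)[C@H](C(C)C)CC[C@]1(C)O[C@H]1[C@H](O)CC(C)=C | intermediate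
17 | angelic acid, (2Z)-2-methylbut-2-enoic acid | C/C=C(/C)C(=O)O | starting material
18 | (2Z)-2-methylbut-2-enoic 2,4,6-trichlorobenzoic anhydride | C/C=C(/C)C(=O)OC(=O)c1c(Cl)cc(Cl)cc1Cl | intermediate
19 | (1R)-1-[(2S,3S)-3-{(3S,4R)-5-[(tert-butyldimethylsilyl)oxy]-4-[(4-methoxyphenyl)methoxy]-3-(propan-2-yl)pentyl}-3-methyloxiran-2-yl]-3-methylbut-3-en-1-yl (2Z)-2-methylbut-2-enoate | CC(C)(C)[Si](C)(C)OC[C@H](OCc1ccc(OC)cc1)[C@H](C(C)C)CC[C@]1(C)O[C@H]1[C@H](OC(=O)/C(C)=C\C)CC(C)=C | intermediate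
20 | (1R)-1-[(2S,3S)-3-{(3S,4R)-5-[(tert-butyldimethylsilyl)oxy]-4-[(4-methoxyphenyl)methoxy]-3-(propan-2-yl)pentyl}-3-methyloxiran-2-yl]-3-oxobutyl (2Z)-2-methylbut-2-enoate | CC(C)(C)[Si](C)(C)OC[C@H](OCc1ccc(OC)cc1)[C@H](C(C)C)CC[C@]1(C)O[C@H]1[C@H](OC(=O)/C(C)=C\C)CC(C)=O | intermediate
21 | (1R)-1-[(2S,3S)-3-{(3S,4R)-5-hydroxy-4-[(4-methoxyphenyl)methoxy]-3-(propan-2-yl)pentyl}-3-methyloxiran-2-yl]-3-oxobutyl (2Z)-2-methylbut-2-enoate | OC[C@H](OCc1ccc(OC)cc1)[C@H](C(C)C)CC[C@]1(C)O[C@H]1[C@H](OC(=O)/C(C)=C\C)CC(C)=O | intermediate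
22 | (1R)-1-[(2S,3S)-3-{(3S,4R)-4-[(4-methoxyphenyl)methoxy]-3-(propan-2-yl)-5-[(trifluoromethanesulfonyl)oxy]pentyl}-3-methyloxiran-2-yl]-3-oxobutyl (2Z)-2-methylbut-2-enoate | O=S(=O)(OC[C@H](OCc1ccc(OC)cc1)[C@H](C(C)C)CC[C@]1(C)O[C@H]1[C@H](OC(=O)/C(C)=C\C)CC(C)=O)C(F)(F)F | intermediate
23 | {(2R,3S)-2-[(4-methoxyphenyl)methoxy]-5-[(2S,3S)-2-methyl-3-{(1R)-1-[(2Z)-2-methylbut-2-enoyloxy]-3-oxobutyl}oxiran-2-yl]-3-(propan-2-yl)pentyl}diphenylsulfonium trifluoromethanesulfonate | c1ccccc1[S+](c1ccccc1)C[C@H](OCc1ccc(OC)cc1)[C@H](C(C)C)CC[C@]1(C)O[C@H]1[C@H](OC(=O)/C(C)=C\C)CC(C)=O.[O-]S(=O)(=O)C(F)(F)F | intermediate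
24 | diphenylsulfonium ylide of 23 (carbanion at C5; 1S,2R,6R,7S,10S) | c1ccccc1[S+](c1ccccc1)[CH-][C@H](OCc1ccc(OC)cc1)[C@H](C(C)C)CC[C@]1(C)O[C@H]1[C@H](OC(=O)/C(C)=C\C)CC(C)=O | intermediate
25 | (1S,2R,4S,5R,6R,7S,10S)-5-(diphenylsulfonio)-1,10-epoxy-6-[(4-methoxyphenyl)methoxy]-2-[(2Z)-2-methylbut-2-enoyloxy]germacran-4-olate (betaine) | C/C=C(/C)C(=O)O[C@@H]1C[C@](C)([O-])[C@H]([S+](c2ccccc2)c2ccccc2)[C@H](OCc2ccc(OC)cc2)[C@H](C(C)C)CC[C@]2(C)O[C@@H]12 | intermediate
26 | (1S,2R,4S,5S,6R,7S,10S)-1,10:4,5-diepoxy-6-[(4-methoxyphenyl)methoxy]germacran-2-yl (2Z)-2-methylbut-2-enoate | C/C=C(/C)C(=O)O[C@@H]1C[C@]2(C)O[C@H]2[C@H](OCc3ccc(OC)cc3)[C@H](C(C)C)CC[C@]2(C)O[C@@H]12 | intermediate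
27 | (1S,2R,4S,5S,6R,7S,10S)-1,10:4,5-diepoxy-6-hydroxygermacran-2-yl (2Z)-2-methylbut-2-enoate | C/C=C(/C)C(=O)O[C@@H]1C[C@]2(C)O[C@H]2[C@H](O)[C@H](C(C)C)CC[C@]2(C)O[C@@H]12 | intermediate
28 | CNP0311463.1, (1S,2R,4S,5S,6R,7S,10S)-6-acetoxy-1,10:4,5-diepoxygermacran-2-yl (2Z)-2-methylbut-2-enoate | C/C=C(/C)C(=O)O[C@@H]1C[C@]2(C)O[C@H]2[C@H](OC(C)=O)[C@H](C(C)C)CC[C@]2(C)O[C@@H]12 | target

Total step count: 17. Longest linear sequence: 17 steps from (−)-menthone.

Steps most likely to fail

1. Step 15 (Proposed new method). The unstabilised ylide may eliminate the C6 alkoxide or be quenched by proton transfer faster than the slow ten-membered ring closes, and the addition may show poor facial selectivity (cis-oxirane or the 4,5-bis-epimer). The fallback uses known chemistry and sets out from 21. Dess–Martin oxidation of the primary alcohol should give keto aldehyde F1. A SmI2-mediated ketone–aldehyde pinacol macrocyclisation (THF, high dilution) should then form the C4–C5 bond as the 4,5-diol F2, of which the (4S,5R) isomer is needed. Selective mesylation of the secondary C5–OH gives mesylate F3, and DBU closes the oxirane by attack of the C4 alkoxide with inversion at C5, which returns to 26.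

2. Step 14. S-Alkylation of the weakly nucleophilic diphenyl sulfide by the β-branched, β-alkoxy triflate may be slower than decomposition of the triflate through participation of the ether or epoxide oxygen. The fallback sets out from 21: an Appel reaction (I2, PPh3, imidazole) should give the stable primary iodide F4, which is ionised with AgOTf in the presence of Ph2S (silver-assisted sulfonium formation) and returns to 23.

3. Step 10. The peracid may also epoxidise the 1,1-disubstituted methallyl alkene, and the threo selectivity may erode. The fallback sets out from 13 and fixes the epoxide first by reagent control: Sharpless asymmetric epoxidation (Ti(OiPr)4, L-(+)-diethyl tartrate, TBHP) should give epoxy alcohol F5, Dess–Martin oxidation gives epoxy aldehyde F6, and chelation-controlled addition of methallyltributylstannane (MgBr2·OEt2) should set C2 threo to the epoxide and return to 16.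

Further compounds
F1 | step 15 | (1R)-1-[(2S,3S)-3-{(3S,4R)-4-[(4-methoxyphenyl)methoxy]-5-oxo-3-(propan-2-yl)pentyl}-3-methyloxiran-2-yl]-3-oxobutyl (2Z)-2-methylbut-2-enoate | O=C[C@H](OCc1ccc(OC)cc1)[C@H](C(C)C)CC[C@]1(C)O[C@H]1[C@H](OC(=O)/C(C)=C\C)CC(C)=O
F2 | step 15 | (1S,2R,4S,5R,6R,7S,10S)-1,10-epoxy-4,5-dihydroxy-6-[(4-methoxyphenyl)methoxy]germacran-2-yl (2Z)-2-methylbut-2-enoate | C/C=C(/C)C(=O)O[C@@H]1C[C@](C)(O)[C@H](O)[C@H](OCc2ccc(OC)cc2)[C@H](C(C)C)CC[C@]2(C)O[C@@H]12
F3 | step 15 | (1S,2R,4S,5R,6R,7S,10S)-1,10-epoxy-4-hydroxy-5-[(methanesulfonyl)oxy]-6-[(4-methoxyphenyl)methoxy]germacran-2-yl (2Z)-2-methylbut-2-enoate | C/C=C(/C)C(=O)O[C@@H]1C[C@](C)(O)[C@H](OS(C)(=O)=O)[C@H](OCc2ccc(OC)cc2)[C@H](C(C)C)CC[C@]2(C)O[C@@H]12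
F4 | step 14 | (1R)-1-[(2S,3S)-3-{(3S,4R)-5-iodo-4-[(4-methoxyphenyl)methoxy]-3-(propan-2-yl)pentyl}-3-methyloxiran-2-yl]-3-oxobutyl (2Z)-2-methylbut-2-enoate | IC[C@H](OCc1ccc(OC)cc1)[C@H](C(C)C)CC[C@]1(C)O[C@H]1[C@H](OC(=O)/C(C)=C\C)CC(C)=O
F5 | step 10 | [(2S,3S)-3-{(3S,4R)-5-[(tert-butyldimethylsilyl)oxy]-4-[(4-methoxyphenyl)methoxy]-3-(propan-2-yl)pentyl}-3-methyloxiran-2-yl]methanol | CC(C)(C)[Si](C)(C)OC[C@H](OCc1ccc(OC)cc1)[C@H](C(C)C)CC[C@]1(C)O[C@H]1CO
F6 | step 10 | (2R,3S)-3-{(3S,4R)-5-[(tert-butyldimethylsilyl)oxy]-4-[(4-methoxyphenyl)methoxy]-3-(propan-2-yl)pentyl}-3-methyloxirane-2-carbaldehyde | CC(C)(C)[Si](C)(C)OC[C@H](OCc1ccc(OC)cc1)[C@H](C(C)C)CC[C@]1(C)O[C@H]1C=O
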